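The runs stem from a simulated flask on assumed constants, and the scatter is random.

Time looks like the small part here: between 3.00 d and 4.00 d the electrophile falls by 4.6 percentage points in Tuesday's run, 0.6 points in Wednesday's and 2.4 points in Saturday's, so I reckon the large part first and treat the stretch to 6.0 d as a correction.

| setting | Tuesday's | Wednesday's | Saturday's | flask |
|---|---|---|---|---|
| electrophile | 16 mM | 36 mM | 24 mM | 24 mM |
| nucleophile | 22.8 mM | 22.8 mM | 46 mM | 22.8 mM |
| buffer base | 72 mM | 72 mM | 72 mM | 72.0 mM |
| buffer acid | 2.4 mM | 2.4 mM | 2.4 mM | 2.40 mM |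
| remark | run made earlier | run made earlier | run made earlier |  |
| time |  |  |  | 6.0 d |

| run | time / d | electrophile / % | target / % |
|---|---|---|---|
| Tuesday's | 0.625 | 86.4 | 8.6 |
| Tuesday's | 1.25 | 79.1 | 6.3 |
| Tuesday's | 2.00 | 70.4 | 5.8 |
| Tuesday's | 3.00 | 65.0 | 5.0 |
| Tuesday's | 4.00 | 60.4 | 3.8 |
| Wednesday's | 0.625 | 85.9 | 6.0 |
| Wednesday's | 1.25 | 78.4 | 1.7 |
| Wednesday's | 2.00 | 75.8 | 0.1 |
| Wednesday's | 3.00 | 70.8 | 0 |
| Wednesday's | 4.00 | 70.2 | 1.6 |
| Saturday's | 0.625 | 77.8 | 9.1 |
| Saturday's | 1.25 | 66.0 | 7.1 |
| Saturday's | 2.00 | 61.0 | 5.9 |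
| Saturday's | 3.00 | 57.1 | 3.1 |
| Saturday's | 4.00 | 54.7 | 2.7 |

(scatter of a reading: 1 percentage point)

* part of the electrophile that has reacted at 6.0 d
* pH of the solution at 6.0 d

Tuesday's run gives 0.278, Wednesday's 0.471 and Saturday's 0.236 for what I call the catch, the electrophile lost by the last reading per nucleophile charged. The flask's c(electrophile) lies between Tuesday's and Wednesday's at the same c(nucleophile), so those catches give a loose bracket of 26.4% to 44.7%, and the percentages lost tighten it to 29.8% to 39.6%.

I suppose that the nucleophile has a rival loss growing with its own concentration, so I draw the reciprocal of the catch as a straight line in c(nucleophile)/c(electrophile). Through Tuesday's and Wednesday's runs, this line gives 0.222 for Saturday's run, against the 0.236 read there, and 0.368 for the flask at 4.00 d. That is 35.0% as my lower bound, and the mean last-day fall continued to 6.0 d gives 40.1% as my upper one. The readings show no pH, so I name none.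

The forecast says 39%, above my lower bound and below my upper, and pH 7.9, “which is largely a guess”.

The flask gives 35.4% and pH 6.57, a catch of 0.373 at 6.0 d against my 0.368 for 4.00 d.

    2 electrophile → self-condensation product B (k = 2.00 × 10⁻⁵ L mol⁻¹ min⁻¹)
    buffer acid ⇌ buffer base + acid, settled at all times (K = 6.30 × 10⁻⁵ M)
    protonated nucleophile ⇌ nucleophile + acid, settled at all times (K = 7.90 × 10⁻⁹ M)
    electrophile + nucleophile → acid + target + leaving group (k = 0.0130 L mol⁻¹ min⁻¹)
    electrophile + target → side product (k = 0.0450 L mol⁻¹ min⁻¹)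
    2 nucleophile → self-condensation product A (k = 0.0530 L mol⁻¹ min⁻¹)

In the flask, the nucleophile, the limiting reagent, stands at 0.81% of its charge, less than the electrophile's 65%. The neighbour flask charged with 91 mM of nucleophile lies far along the same line, which gives a catch of 0.125 for 4.00 d and so a loss of 47.4%. That neighbour flask loses more than this by 6.0 d, namely 58.5%, a catch of 0.154.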